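**Retrosynthetic overview**
- The two ring-B phenols are unmasked last from aryl chlorides (borylation/oxidation); until then the chlorines keep ring B and the benzylic C2–O bond inert to oxidation, acid, base and heat.
- The C8 prenyl group comes from the 5-O-prenyl ether by a Claisen–Cope relay.
- The pyran ring is closed at O1–C8a by a visible-light arene radical-cation ipso-substitution: the C2 carbinol displaces one of two equivalent OMOM groups, with retention at C2.
- C4–C4a is made by opening an enantiopure 2-aryloxetane with a 2,6-bis(MOM-oxy)aryllithium; the oxetane comes from a purchased (R)-chlorohydrin that supplies C2.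
- Ring order: rings A and B are bought; a transient oxetane is formed in step 1 and opened in step 3; ring C (pyran) is formed in step 4.

Assumption: (R)-2-chloro-1-(2,4-dichlorophenyl)ethanol (azole-antifungal intermediate, sold as either enantiomer in ≥99% ee) is taken as the cheap commercial source of the C2 stereocentre.

**Step 1**
Reactants: 1 (R)-2-chloro-1-(2,4-dichlorophenyl)ethanol
Product: 3 (S)-2-(2,4-dichlorophenyl)oxetane, via (R)-2-(2,4-dichlorophenyl)oxirane 2 (not isolated)
Conditions: t-BuOK (1.1 equiv), t-BuOH, rt, 30 min; then Me3S(O)I (3 equiv), t-BuOK (3 equiv), 60 °C, 48 h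
Reagents that add atoms: trimethylsulfoxonium iodide, C[S+](C)(C)=O.[I-] (the new ring CH2)
Why: Williamson closure to the epoxide followed by Corey–Chaykovsky-type epoxide-to-oxetane ring expansion (ylide attack at the unhindered CH2, then 4-exo-tet closure) never breaks the benzylic C–O bond, so the bought configuration is carried over unchanged (R→S is only a CIP priority change).

**Step 2**
Reactants: 4 5-methoxybenzene-1,3-diol (5-methoxyresorcinol)
Product: 5 1-methoxy-3,5-bis(methoxymethoxy)benzene
Conditions: NaH (2.4 equiv), MOMCl (2.4 equiv), DMF, 0 °C → rt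
Reagents that add atoms: chloromethyl methyl ether, COCCl
Why: Williamson etherification (MOM protection) of both phenols gives a symmetric arene whose C–H between the two OMOM groups is the strongest ortho-metalation site.

**Step 3**
Reactants: 5 1-methoxy-3,5-bis(methoxymethoxy)benzene, 3 (S)-2-(2,4-dichlorophenyl)oxetane
Product: 7 (1S)-1-(2,4-dichlorophenyl)-3-[4-methoxy-2,6-bis(methoxymethoxy)phenyl]propan-1-ol, via [4-methoxy-2,6-bis(methoxymethoxy)phenyl]lithium 6 (not isolated)
Conditions: 5 (1.2 equiv), n-BuLi, THF, 0 °C, 1 h; then 3, BF3·OEt2, −78 °C, 1 h; H2O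
Reagents that add atoms: n-butyllithium, CCCC[Li] (lithium of 6 only; nothing of it remains in 7)
Why: Directed ortho-metalation between the two OMOM groups, then BF3-promoted SN2 opening of the oxetane at its unsubstituted CH2 (the benzylic carbon is hindered and deactivated by the chlorines), forms C4–C4a without touching the stereocentre.

**Step 4**
Reactants: 7 (1S)-1-(2,4-dichlorophenyl)-3-[4-methoxy-2,6-bis(methoxymethoxy)phenyl]propan-1-ol
Product: 9 (2S)-2-(2,4-dichlorophenyl)-7-methoxy-3,4-dihydro-2H-chromen-5-ol, via (2S)-2-(2,4-dichlorophenyl)-7-methoxy-5-(methoxymethoxy)chroman 8 (not isolated)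
Conditions: 9-mesityl-3,6-di-tert-butyl-10-phenylacridinium BF4 (5 mol%), DCE/TFE 4:1 (0.02 M), 450 nm LEDs, N2, rt; then MeOH, HCl (1 M), 50 °C
Reagents that add atoms: none
Why: Proposed new method: the excited acridinium (about +2.1 V vs SCE) oxidises only the trialkoxy ring A of 7 (about +1.4 V; the dichlorophenyl ring lies above +2.3 V) to its radical cation, the tethered C2–OH adds through a six-membered transition state to one of the two equivalent OMOM-bearing ipso carbons, the ketal-type cyclohexadienyl radical expels methoxymethanol (irreversible, the hemiformal falls apart) and the acridine radical reduces the product radical cation, so the O1–C8a bond and the pyran ring form in a redox-neutral cycle while the C2–O bond is never broken and the (S) configuration is retained; the closest known reaction type is acridinium-photocatalysed cation-radical-accelerated SNAr of alkoxyarenes with azole and amine nucleophiles, not shown for an alcohol nucleophile, for chroman ring closure or with OMOM as leaving group; the acid methanolysis that follows is an ordinary MOM cleavage.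

**Step 5**
Reactants: 9 (2S)-2-(2,4-dichlorophenyl)-7-methoxy-3,4-dihydro-2H-chromen-5-ol
Product: 10 (2S)-2-(2,4-dichlorophenyl)-7-methoxy-5-[(3-methylbut-2-en-1-yl)oxy]-3,4-dihydro-2H-chromene
Conditions: prenyl bromide (1.3 equiv), K2CO3, acetone, 56 °C
Reagents that add atoms: 1-bromo-3-methylbut-2-ene (prenyl bromide), CC(C)=CCBr
Why: Williamson O-alkylation of the only phenol; K2CO3/acetone favours O- over C-alkylation.

**Step 6**
Reactants: 10 (2S)-2-(2,4-dichlorophenyl)-7-methoxy-5-[(3-methylbut-2-en-1-yl)oxy]-3,4-dihydro-2H-chromene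
Product: 13 (2S)-2-(2,4-dichlorophenyl)-7-methoxy-8-(3-methylbut-2-en-1-yl)-3,4-dihydro-2H-chromen-5-ol, via Claisen ortho-dienone 11 (not isolated), via Cope para-dienone 12 (not isolated)
Conditions: PhNEt2, 200 °C (sealed tube), 3 h
Reagents that add atoms: none
Why: Aromatic Claisen rearrangement to the congested C6 dienone, then Cope rearrangement to C8 (para to O5, the para-Claisen relay used for 8-prenylflavonoids) and tautomerisation, delivers a normal prenyl group at C8; C2 is not involved and cannot ionise because of the electron-poor dichlorophenyl group.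

**Step 7**
Reactants: 13 (2S)-2-(2,4-dichlorophenyl)-7-methoxy-8-(3-methylbut-2-en-1-yl)-3,4-dihydro-2H-chromen-5-ol
Product: 15 4-[(2S)-5-hydroxy-7-methoxy-8-(3-methylbut-2-en-1-yl)-3,4-dihydro-2H-chromen-2-yl]benzene-1,3-diol (CNP0115018.1), via bis(pinacolboronate) 14 (not isolated)
Conditions: XPhos Pd G3 (8 mol%), B2pin2 (3.5 equiv), KOAc (6 equiv), 1,4-dioxane, 100 °C; then 30% H2O2, THF/pH 7.4 phosphate buffer, 0 °C → rt
Reagents that add atoms: hydrogen peroxide, OO (the two new phenol oxygens); bis(pinacolato)diboron, CC1(C)OB(OC1(C)C)B1OC(C)(C)C(C)(C)O1 (boryl groups of 14 only)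
Why: Miyaura borylation of both aryl chlorides followed by ipso-oxidation of the C–B bonds at neutral pH and ≤ rt installs the 2′,4′-OH groups without generating hot phenoxide, which would open the flavan through a quinone methide and racemise C2; the prenyl alkene is inert to neutral H2O2.

**Compound list**
1 | (R)-2-chloro-1-(2,4-dichlorophenyl)ethanol | O[C@@H](CCl)c1ccc(Cl)cc1Cl | starting material
2 | (R)-2-(2,4-dichlorophenyl)oxirane | O1[C@H](c2ccc(Cl)cc2Cl)C1 | intermediate
3 | (S)-2-(2,4-dichlorophenyl)oxetane | O1[C@H](c2ccc(Cl)cc2Cl)CC1 | intermediate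
4 | 5-methoxybenzene-1,3-diol | COc1cc(O)cc(O)c1 | starting material
5 | 1-methoxy-3,5-bis(methoxymethoxy)benzene | COCOc1cc(OC)cc(OCOC)c1 | intermediate
6 | [4-methoxy-2,6-bis(methoxymethoxy)phenyl]lithium | [Li]c1c(OCOC)cc(OC)cc1OCOC | intermediate
7 | (1S)-1-(2,4-dichlorophenyl)-3-[4-methoxy-2,6-bis(methoxymethoxy)phenyl]propan-1-ol | O[C@H](c1ccc(Cl)cc1Cl)CCc1c(OCOC)cc(OC)cc1OCOC | intermediate
8 | (2S)-2-(2,4-dichlorophenyl)-7-methoxy-5-(methoxymethoxy)-3,4-dihydro-2H-chromene | COc1cc(OCOC)c2c(c1)O[C@H](c1ccc(Cl)cc1Cl)CC2 | intermediate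
9 | (2S)-2-(2,4-dichlorophenyl)-7-methoxy-3,4-dihydro-2H-chromen-5-ol | COc1cc(O)c2c(c1)O[C@H](c1ccc(Cl)cc1Cl)CC2 | intermediate
10 | (2S)-2-(2,4-dichlorophenyl)-7-methoxy-5-[(3-methylbut-2-en-1-yl)oxy]-3,4-dihydro-2H-chromene | COc1cc(OCC=C(C)C)c2c(c1)O[C@H](c1ccc(Cl)cc1Cl)CC2 | intermediate
11 | (2S)-2-(2,4-dichlorophenyl)-7-methoxy-6-(2-methylbut-3-en-2-yl)-3,4-dihydro-2H-chromen-5(6H)-one (C6 epimers) | O=C1C(C(C)(C)C=C)C(OC)=CC2=C1CC[C@@H](c1ccc(Cl)cc1Cl)O2 | intermediate
12 | (2S)-2-(2,4-dichlorophenyl)-7-methoxy-8-(3-methylbut-2-en-1-yl)-3,4-dihydro-2H-chromen-5(8H)-one (C8 epimers) | O=C1C=C(OC)C(CC=C(C)C)C2=C1CC[C@@H](c1ccc(Cl)cc1Cl)O2 | intermediate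
13 | (2S)-2-(2,4-dichlorophenyl)-7-methoxy-8-(3-methylbut-2-en-1-yl)-3,4-dihydro-2H-chromen-5-ol | COc1cc(O)c2c(c1CC=C(C)C)O[C@H](c1ccc(Cl)cc1Cl)CC2 | intermediate
14 | (2S)-2-[2,4-bis(4,4,5,5-tetramethyl-1,3,2-dioxaborolan-2-yl)phenyl]-7-methoxy-8-(3-methylbut-2-en-1-yl)-3,4-dihydro-2H-chromen-5-ol | COc1cc(O)c2c(c1CC=C(C)C)O[C@H](c1ccc(B3OC(C)(C)C(C)(C)O3)cc1B1OC(C)(C)C(C)(C)O1)CC2 | intermediate
15 | 4-[(2S)-5-hydroxy-7-methoxy-8-(3-methylbut-2-en-1-yl)-3,4-dihydro-2H-chromen-2-yl]benzene-1,3-diol | COc1cc(O)c2c(c1CC=C(C)C)O[C@H](c1ccc(O)cc1O)CC2 | target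

**Totals**
Total steps: 7. Longest linear sequence: 6 steps (1 → 3 → 7 → 9 → 10 → 13 → 15).

**Steps most likely to fail, with fallbacks**

Step 4 (the proposed new photochemical ring closure). It may fail through slow ipso-attack, benzylic deprotonation of the radical cation, or exchange of the remaining OMOM by released methanol. The fallback uses known chemistry, sets out from 7 and comes back at 9. A Mitsunobu reaction of 7 with 4-nitrobenzoic acid (PPh3, DIAD, THF, 0 °C → rt) inverts C2 and gives (1R)-1-(2,4-dichlorophenyl)-3-[4-methoxy-2,6-bis(methoxymethoxy)phenyl]propyl 4-nitrobenzoate F1. Methanolysis (K2CO3, MeOH, rt) gives (1R)-1-(2,4-dichlorophenyl)-3-[4-methoxy-2,6-bis(methoxymethoxy)phenyl]propan-1-ol F2. HCl in MeOH (50 °C) removes both MOM groups to give 2-[(3R)-3-(2,4-dichlorophenyl)-3-hydroxypropyl]-5-methoxybenzene-1,3-diol F3. An intramolecular Mitsunobu etherification (PPh3, DIAD, THF, 0 °C) by either of the two equivalent phenols closes O1–C2 with a second inversion and gives (S)-9.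

Step 6 (Claisen–Cope relay). The C6 dienone can tautomerise to the 6-(1,1-dimethylallyl) phenol instead of undergoing the Cope shift. The fallback sets out from 8 (isolated by leaving out the acid treatment in step 4) and comes back at 13. NBS (CH2Cl2, −20 °C) brominates the position between OMe and the ring oxygen, as in 5,7-di-O-alkylflavans, to give (2S)-8-bromo-2-(2,4-dichlorophenyl)-7-methoxy-5-(methoxymethoxy)-3,4-dihydro-2H-chromene F4. Stille coupling with tributyl(3-methylbut-2-en-1-yl)stannane (Pd(PPh3)4, DMF, 100 °C; the aryl chlorides do not react) gives (2S)-2-(2,4-dichlorophenyl)-7-methoxy-5-(methoxymethoxy)-8-(3-methylbut-2-en-1-yl)-3,4-dihydro-2H-chromene F5. Mild HCl/MeOH (40 °C) removes the MOM group to give 13.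

Step 7 (double borylation/oxidation). The 2′-chloride is hindered, the boronate may protodeboronate, and the product is prone to racemisation. The fallback sets out from 13 and comes back at 15 directly: Pd-catalysed hydroxylation of both C–Cl bonds with hydroxide (tBuBrettPhos Pd G3, KOH, 1,4-dioxane/H2O, 80 °C, short reaction time, pH 6 quench, ee checked by chiral HPLC). No new compound is made (F0).

**Further compounds**
F1 | step 4 | (1R)-1-(2,4-dichlorophenyl)-3-[4-methoxy-2,6-bis(methoxymethoxy)phenyl]propyl 4-nitrobenzoate | O=C(O[C@@H](c1ccc(Cl)cc1Cl)CCc1c(OCOC)cc(OC)cc1OCOC)c1ccc(cc1)[N+](=O)[O-]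
F2 | step 4 | (1R)-1-(2,4-dichlorophenyl)-3-[4-methoxy-2,6-bis(methoxymethoxy)phenyl]propan-1-ol | O[C@@H](c1ccc(Cl)cc1Cl)CCc1c(OCOC)cc(OC)cc1OCOC
F3 | step 4 | 2-[(3R)-3-(2,4-dichlorophenyl)-3-hydroxypropyl]-5-methoxybenzene-1,3-diol | O[C@@H](c1ccc(Cl)cc1Cl)CCc1c(O)cc(OC)cc1O
F4 | step 6 | (2S)-8-bromo-2-(2,4-dichlorophenyl)-7-methoxy-5-(methoxymethoxy)-3,4-dihydro-2H-chromene | COc1cc(OCOC)c2c(c1Br)O[C@H](c1ccc(Cl)cc1Cl)CC2
F5 | step 6 | (2S)-2-(2,4-dichlorophenyl)-7-methoxy-5-(methoxymethoxy)-8-(3-methylbut-2-en-1-yl)-3,4-dihydro-2H-chromene | COc1cc(OCOC)c2c(c1CC=C(C)C)O[C@H](c1ccc(Cl)cc1Cl)CC2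
F0 | step 7 | none | none
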